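**Retrosynthetic overview**
1. Last step is acetylation of the secondary 3β-OH; the butenolide arrives intact by C12–C13 cross-electrophile coupling of a primary iodide with 4-bromofuran-2(5H)-one.
2. The 9α-OH/8β-H pair comes from an 8α,9α-epoxide: the C9–O bond is the key bond, made by α-face epoxidation of a Δ8(9) alkene, and hydride then opens the epoxide at C8 with inversion (one pot with ester reduction).
3. The Δ8(9) ester comes from eliminative methanolysis of the lactone of 3β-hydroxysclareolide.
4. The C3–O bond is made first, by enzymatic C–H hydroxylation of (+)-sclareolide.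
5. Ring order: rings A and B are taken intact from sclareolide, its lactone ring is opened in step 2 and not re-formed, and the butenolide ring is bought preformed; no ring is built.

Assumption: labdane numbering and α/β descriptors are used (β = face of the C10 methyl); the target is read as (3S,5S,8R,9R,10S), the normal labdane series of (+)-sclareolide, and 4-bromofuran-2(5H)-one is bought (it is also one step from tetronic acid).

**Route**

Step 1
Reactants: 1 (+)-sclareolide
Product: 2 3β-hydroxysclareolide
Conditions: engineered P450BM3 variant (C3-selective heme monooxygenase, E. coli lysate), NADP+ (cat.), phosphite dehydrogenase, Na2HPO3, air, KPi buffer pH 8, 5% DMSO, 25 °C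
Reagents that add atoms: dioxygen O=O
Why: Biocatalytic C–H hydroxylation by the P450 oxygen-rebound mechanism, known for sclareolide, replaces the equatorial 3β-H with retention, so the active site sets both the site (C3 over C2) and the 3S configuration.

Step 2
Reactants: 2 3β-hydroxysclareolide
Product: 3 methyl 3β-hydroxy-13,14,15,16-tetranorlabd-8(9)-en-12-oate
Conditions: conc. H2SO4 (10 vol %), MeOH, reflux, 36 h; AgNO3–silica chromatography, lactone and minor alkene isomers resubjected
Reagents that add atoms: methanol CO
Why: Acid-catalysed alkyl–oxygen cleavage of the tertiary lactone, Fischer esterification and E1 elimination under equilibrating conditions funnel to the thermodynamically preferred tetrasubstituted Δ8(9) alkene; no stereocentre is formed, and C8/C9 are deliberately made planar to be rebuilt in steps 3 and 4.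

Step 3
Reactants: 3 methyl 3β-hydroxy-13,14,15,16-tetranorlabd-8(9)-en-12-oate
Product: 4 methyl 8α,9α-epoxy-3β-hydroxy-13,14,15,16-tetranorlabdan-12-oate
Conditions: dimethyldioxirane (1.1 equiv), acetone, −20 to 0 °C
Reagents that add atoms: dimethyldioxirane CC1(C)OO1
Why: Concerted electrophilic epoxidation of the electron-rich tetrasubstituted alkene from the α face, because the axial C10 methyl shields the β face, forms the key C9–O bond with 9α configuration; the neutral reagent avoids acid opening and E1cB opening of the β,γ-epoxy ester and oxidises the secondary alcohol far more slowly.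

Step 4
Reactants: 4 methyl 8α,9α-epoxy-3β-hydroxy-13,14,15,16-tetranorlabdan-12-oate
Product: 6 13,14,15,16-tetranorlabdane-3β,9α,12-triol (8βH), via epoxy diol 5 (not isolated)
Conditions: LiAlH4 (5 equiv), THF, 0 °C, 30 min; then reflux, 16 h; aqueous work-up
Reagents that add atoms: none
Why: Proposed new method: one-pot ester reduction followed by alkoxide-directed intramolecular SN2 hydride opening of a fully substituted epoxide at its distal tertiary carbon — the ester is reduced first (fast at 0 °C) to the C12 alkoxy(hydrido)aluminate of 5, which lies on the β face next to C8, so on heating hydride is delivered through a seven-membered transition state anti to the C8–O bond (trans-diaxial Fürst–Plattner opening; attack at the neopentyl C9 is blocked), inverting C8 to 8β-H/8α-methyl while the 9α-oxygen from step 3 is kept; the closest known reaction types are the hydroxyl-directed aluminium hydride opening of 2,3-epoxy alcohols to 1,3-diols and the intermolecular LiAlH4 or LiEt3BH reduction of hindered epoxides.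

Step 5
Reactants: 6 13,14,15,16-tetranorlabdane-3β,9α,12-triol (8βH)
Product: 7 12-iodo-13,14,15,16-tetranorlabdane-3β,9α-diol (8βH)
Conditions: PPh3 (1.2 equiv), I2 (1.2 equiv), imidazole (2.5 equiv), THF, 0 °C to rt
Reagents that add atoms: iodine II
Why: Appel-type iodination (alkoxyphosphonium formation, then SN2 by iodide) is selective for the primary alcohol; the neopentyl-like secondary 3β-OH and the tertiary 9α-OH do not react, and no stereocentre is touched.

Step 6
Reactants: 7 12-iodo-13,14,15,16-tetranorlabdane-3β,9α-diol (8βH); 8 4-bromofuran-2(5H)-one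
Product: 9 3β,9α-dihydroxylabd-13-en-15,16-olide (8βH)
Conditions: NiBr2(MeOCH2CH2OMe) (10 mol %), 4,4′-di-tert-butyl-2,2′-bipyridine (10 mol %), Zn dust (2 equiv), DMA, 25–40 °C
Reagents that add atoms: none
Why: Nickel-catalysed reductive cross-electrophile coupling: the alkenyl bromide adds to low-valent nickel, the primary alkyl radical from the iodide is captured, and C(sp3)–C(sp2) reductive elimination joins C12 to C13; free alcohols are tolerated and no stereocentre is formed.

Step 7
Reactants: 9 3β,9α-dihydroxylabd-13-en-15,16-olide (8βH)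
Product: 10 3β-acetoxy-9α-hydroxylabd-13-en-15,16-olide (8βH)
Conditions: Ac2O (1.5 equiv), pyridine, 4-(dimethylamino)pyridine (5 mol %), CH2Cl2, 0 °C to rt
Reagents that add atoms: acetic anhydride CC(=O)OC(C)=O
Why: Nucleophile-catalysed acylation takes only the equatorial secondary 3β-OH; the axial, fully substituted 9α-OH is inert under these conditions, and the C3 configuration is retained.

**Compound list**
1 | (+)-sclareolide (13,14,15,16-tetranorlabdan-12,8α-olide) | C1CC[C@@]2(C)[C@@H](CC[C@@](C)(O3)[C@@H]2CC3=O)C1(C)C | starting material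
2 | 3β-hydroxysclareolide | O[C@H]1CC[C@@]2(C)[C@@H](CC[C@@](C)(O3)[C@@H]2CC3=O)C1(C)C | intermediate
3 | methyl 3β-hydroxy-13,14,15,16-tetranorlabd-8(9)-en-12-oate | O[C@H]1CC[C@@]2(C)[C@@H](CCC(C)=C2CC(=O)OC)C1(C)C | intermediate
4 | methyl 8α,9α-epoxy-3β-hydroxy-13,14,15,16-tetranorlabdan-12-oate | O[C@H]1CC[C@@]2(C)[C@@H](CC[C@@]3(C)O[C@@]23CC(=O)OC)C1(C)C | intermediate
5 | 8α,9α-epoxy-13,14,15,16-tetranorlabdane-3β,12-diol (present as its aluminium alkoxide) | O[C@H]1CC[C@@]2(C)[C@@H](CC[C@@]3(C)O[C@@]23CCO)C1(C)C | intermediate (not isolated)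
6 | 13,14,15,16-tetranorlabdane-3β,9α,12-triol, 8βH (C17 methyl α, equatorial) | O[C@H]1CC[C@@]2(C)[C@@H](CC[C@@H](C)[C@]2(O)CCO)C1(C)C | intermediate
7 | 12-iodo-13,14,15,16-tetranorlabdane-3β,9α-diol, 8βH | O[C@H]1CC[C@@]2(C)[C@@H](CC[C@@H](C)[C@]2(O)CCI)C1(C)C | intermediate
8 | 4-bromofuran-2(5H)-one | BrC1=CC(=O)OC1 | starting material
9 | 3β,9α-dihydroxylabd-13-en-15,16-olide, 8βH (C15 carbonyl, C16 CH2–O) | O[C@H]1CC[C@@]2(C)[C@@H](CC[C@@H](C)[C@]2(O)CCC2=CC(=O)OC2)C1(C)C | intermediate
10 | 3β-acetoxy-9α-hydroxylabd-13-en-15,16-olide, (3S,5S,8R,9R,10S) | CC(=O)O[C@H]1CC[C@@]2(C)[C@@H](CC[C@@H](C)[C@]2(O)CCC2=CC(=O)OC2)C1(C)C | target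

**Step count and risks**
Total steps: 7. Longest linear sequence: 7 steps (1 to 10); 8 is bought.

Three steps most likely to fail:

Step 2. The elimination may give too much of the Δ7 and Δ8(17) isomers, relactonise, or give 8-epi-sclareolide. Fallback, setting out from 2 and coming back at 3, places the alkene by mechanism instead of by equilibrium. The lactone enolate (LiN(iPr)2, 2.2 equiv, THF, −78 °C) is selenenylated with PhSeBr on the less hindered α face to give 11α-(phenylselanyl)-3β-hydroxysclareolide F1. H2O2 and pyridine in CH2Cl2 then effect selenoxide syn-elimination across C9–C11 to give 3β-hydroxy-13,14,15,16-tetranorlabd-9(11)-en-12,8α-olide F2. SmI2 (THF, tBuOH, −78 °C) cleaves the allylic C8–O bond reductively, and protonation of the dienolate at C11 gives 3β-hydroxy-13,14,15,16-tetranorlabd-8(9)-en-12-oic acid F3. Me3SiCHN2 in MeOH–toluene converts this acid into 3.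

Step 4 (the proposed new step). SN2 hydride delivery to a tertiary epoxide carbon that is 1,3-diaxial to the C10 methyl may be too slow, and elimination or rearrangement can compete. Fallback by known chemistry, setting out from 4 and coming back at 6: LiAlH4 at −20 °C reduces only the ester, and the epoxy diol 5 is isolated this time. Diethylaluminium 2,2,6,6-tetramethylpiperidide, Et2Al(NC9H18) (5 equiv, toluene, 0 °C), isomerises the epoxide by removing a C17 proton syn to oxygen, giving the allylic alcohol 13,14,15,16-tetranorlabd-8(17)-ene-3β,9α,12-triol F4. Hydrogen-atom-transfer hydrogenation (Mn(dpm)3 with dpm = 2,2,6,6-tetramethylheptane-3,5-dionate, cat.; PhSiH3, tBuOOH, iPrOH, 25 °C) reduces the exocyclic alkene through the tertiary C8 radical under thermodynamic control to the equatorial 8α-methyl compound 6.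

Step 6. The coupling may suffer from reduction or homocoupling of the bromobutenolide and β-hydride loss from the alkylnickel. Fallback, setting out from 7 and coming back at 9, builds the butenolide from a furan. Copper-catalysed alkyl–Grignard coupling of 7 with 3-furylmagnesium bromide (from 3-bromofuran and iPrMgCl·LiCl; 4 equiv to allow for the two OH groups; Li2CuCl4 5 mol %, THF, −20 to 0 °C) gives 15,16-epoxylabda-13(16),14-diene-3β,9α-diol F5. Photooxygenation in the presence of a hindered base (O2, hν, 5,10,15,20-tetraphenylporphyrin, iPr2NEt, CH2Cl2, −78 °C) gives regioselectively the γ-hydroxybutenolide 3β,9α,16-trihydroxylabd-13-en-15,16-olide F6 as C16 epimers. NaBH4 in EtOH followed by acidification reduces the lactol carbon and relactonises to 9.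

**Further compounds**
F1 | step 2 | 11α-(phenylselanyl)-3β-hydroxysclareolide | O[C@H]1CC[C@@]2(C)[C@@H](CC[C@@](C)(O3)[C@@H]2[C@H]([Se]c2ccccc2)C3=O)C1(C)C
F2 | step 2 | 3β-hydroxy-13,14,15,16-tetranorlabd-9(11)-en-12,8α-olide | O[C@H]1CC[C@@]2(C)[C@@H](CC[C@@]3(C)OC(=O)C=C23)C1(C)C
F3 | step 2 | 3β-hydroxy-13,14,15,16-tetranorlabd-8(9)-en-12-oic acid | O[C@H]1CC[C@@]2(C)[C@@H](CCC(C)=C2CC(=O)O)C1(C)C
F4 | step 4 | 13,14,15,16-tetranorlabd-8(17)-ene-3β,9α,12-triol | O[C@H]1CC[C@@]2(C)[C@@H](CCC(=C)[C@]2(O)CCO)C1(C)C
F5 | step 6 | 15,16-epoxylabda-13(16),14-diene-3β,9α-diol, 8βH | O[C@H]1CC[C@@]2(C)[C@@H](CC[C@@H](C)[C@]2(O)CCc2ccoc2)C1(C)C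
F6 | step 6 | 3β,9α,16-trihydroxylabd-13-en-15,16-olide, 8βH (C16 epimers) | O[C@H]1CC[C@@]2(C)[C@@H](CC[C@@H](C)[C@]2(O)CCC2=CC(=O)OC2O)C1(C)C
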